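**Retrosynthetic overview**
- The target is opened at the seven O-benzyl ethers and at the C3 ester. This gives penta-O-benzyl-(−)-epigallocatechin and 3,4-bis(benzyloxy)-5-methoxybenzoic acid.
- The cis-(2R,3R) alcohol comes from the racemic flavan-3-one by dynamic asymmetric transfer hydrogenation. The ketone comes from a 3-bromoflavylium salt by hydride addition at C4 and exchange of C3–Br for C3–B and then C3–O.
- The strategy rests on ring C (O1, C2, C3, C4, C4a, C8a). It is the furan ring of a 2-arylbenzofuran enlarged by one carbon, C3, which lies between C2 and C4 and carries the ester oxygen. Dibromocarbene supplies this carbon as C–Br and forms the bonds C2–C3 and C3–C4.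
- The benzofuran comes from Sonogashira coupling and 5-endo-dig cyclisation of 3,5-bis(benzyloxy)-2-iodophenol with the arylacetylene made from 3,4,5-tris(benzyloxy)benzaldehyde.
- Ring order: rings A and B and the galloyl ring are bought; the furan ring is closed first (step 3) and then expanded to ring C (step 4).

Key step: step 4

Assumption: RuCl(p-cymene)[(R,R)-TsDPEN] is taken to give the 3R alcohol, by analogy with 2-arylcycloalkanones in which the aryl-bearing α-carbon plays the part of the aryl group of acetophenone; if correlation of the product showed the opposite sense, the (S,S)-complex would be used instead.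

**Step 1**
Reactants: 1 3,5-bis(benzyloxy)phenol
Product: 2 3,5-bis(benzyloxy)-2-iodophenol
Conditions: NIS (1.0 equiv), CH2Cl2, −20 °C to 0 °C, dark
Reagents that add atoms: N-iodosuccinimide, O=C1CCC(=O)N1I
Why: Electrophilic aromatic iodination, in which the hydroxyl group should direct iodine to its ortho position C2 (hydrogen bonding to the reagent in a non-polar solvent) while C4 is shielded by two flanking benzyloxy groups, and one equivalent of reagent limits di-iodination.

**Step 2**
Reactants: 3 3,4,5-tris(benzyloxy)benzaldehyde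
Product: 4 1,2,3-tris(benzyloxy)-5-ethynylbenzene
Conditions: dimethyl (1-diazo-2-oxopropyl)phosphonate, K2CO3, MeOH/THF, 0 °C to rt
Reagents that add atoms: dimethyl (1-diazo-2-oxopropyl)phosphonate, CC(=O)C(=[N+]=[N-])P(=O)(OC)OC
Why: Seyferth–Gilbert homologation in the Ohira–Bestmann variant, in which methanolysis of the acetyl group releases the diazomethylphosphonate anion, this olefinates the non-enolisable aldehyde, and the diazoalkene loses N2 with a 1,2-hydrogen shift to give the terminal alkyne.

**Step 3**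
Reactants: 2 3,5-bis(benzyloxy)-2-iodophenol; 4 1,2,3-tris(benzyloxy)-5-ethynylbenzene
Product: 6 4,6-bis(benzyloxy)-2-[3,4,5-tris(benzyloxy)phenyl]benzofuran, via alkynylphenol 5 (not isolated)
Conditions: PdCl2(PPh3)2 (3 mol%), CuI (6 mol%), Et3N, DMF, degassed, 70 °C
Reagents that add atoms: none
Why: Sonogashira coupling of the aryl iodide with the terminal alkyne, followed in the same flask by 5-endo-dig cycloisomerisation of the ortho-alkynylphenol 5 (metal-activated alkyne, amine base), which is the standard one-pot route to 2-arylbenzofurans.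

**Step 4**
Reactants: 6 4,6-bis(benzyloxy)-2-[3,4,5-tris(benzyloxy)phenyl]benzofuran; 7 bromoform
Product: 10 5,7-bis(benzyloxy)-3-bromo-2-[3,4,5-tris(benzyloxy)phenyl]chromenylium bromide, via dibromocyclopropane adduct 8 (not isolated), via tert-butyl ketal 9 (not isolated)
Conditions: CHBr3 (3 equiv), KOt-Bu (portionwise), toluene, −20 °C to rt; aqueous wash; then 33% HBr in AcOH (slight excess), Et2O, 0 °C, salt collected by filtration
Reagents that add atoms: bromoform (7), BrC(Br)Br; hydrogen bromide, Br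
Why: Dibromocarbene, formed by α-elimination from bromoform with tert-butoxide, adds as an electrophile in a concerted [2+1] manner to the C2=C3 bond of the benzofuran to give the gem-dibromocyclopropane 8. This adduct should open at once by a disrotatory two-electron electrocyclic cleavage of the old furan C2–C3 bond as the endo bromide leaves, so the carbene carbon becomes C3 of the flavylium ion, bonded to C2 and C4, and the allyl cation is the aromatic benzopyrylium. Ring C is thus made by enlargement of the furan through opening of the bicyclic adduct, not by a cyclisation, and no stereocentre results. The closest known reaction type is the Ciamician–Dennstedt-type dihalocarbene ring expansion of indoles, indenes and benzofurans to 3-haloquinolines, 2-halonaphthalenes and 3-halochromenes. The selectivity needed is addition at the furan double bond and not at the alkoxyarene rings or benzylic C–H bonds, which the enol ether character of that bond, reinforced by the two ring A benzyloxy groups, should secure. tert-Butoxide is expected to cap the cation as the C2 ketal 9, and a short cold treatment with HBr re-ionises it to the flavylium bromide, which is stabilised by the C2 aryl and ring A alkoxy groups and precipitates from ether.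

**Step 5**
Reactants: 10 5,7-bis(benzyloxy)-3-bromo-2-[3,4,5-tris(benzyloxy)phenyl]chromenylium bromide
Product: 11 5,7-bis(benzyloxy)-3-bromo-2-[3,4,5-tris(benzyloxy)phenyl]-4H-chromene
Conditions: NaBH4, THF/MeCN, −20 °C to 0 °C, argon
Reagents that add atoms: none
Why: Borohydride reduction of a flavylium salt, in which hydride should add at the unsubstituted C4 terminus and not at C2, which is flanked by the aryl group and the bromine, to give the neutral flav-2-ene with the vinylic bromide intact; addition at C2 would leave the same vinylic C3 bromide, so the later borylation, oxidation and tautomerisation should tolerate either regiochemistry.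

**Step 6**
Reactants: 11 5,7-bis(benzyloxy)-3-bromo-2-[3,4,5-tris(benzyloxy)phenyl]-4H-chromene
Product: 12 2-{5,7-bis(benzyloxy)-2-[3,4,5-tris(benzyloxy)phenyl]-4H-chromen-3-yl}-4,4,5,5-tetramethyl-1,3,2-dioxaborolane
Conditions: B2pin2, PdCl2(dppf) (5 mol%), KOAc, 1,4-dioxane, 80 °C, argon
Reagents that add atoms: bis(pinacolato)diboron, CC1(C)OB(OC1(C)C)B1OC(C)(C)C(C)(C)O1
Why: Miyaura borylation, with oxidative addition of zerovalent palladium into the alkenyl C–Br bond, acetate-assisted transmetalation with the diboron reagent and reductive elimination, under a weak base that the benzyl ethers and the enol ether tolerate.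

**Step 7**
Reactants: 12 2-{5,7-bis(benzyloxy)-2-[3,4,5-tris(benzyloxy)phenyl]-4H-chromen-3-yl}-4,4,5,5-tetramethyl-1,3,2-dioxaborolane
Product: 14 rac-5,7-bis(benzyloxy)-2-[3,4,5-tris(benzyloxy)phenyl]chroman-3-one, via enol 13 (not isolated)
Conditions: 30% H2O2, aq NaHCO3, THF, 0 °C; Na2S2O3 quench
Reagents that add atoms: hydrogen peroxide, OO
Why: Oxidation of an alkenyl boronate, in which hydroperoxide adds to boron, the alkenyl group migrates from boron to oxygen, and hydrolysis gives enol 13, which tautomerises to the flavan-3-one; C2 becomes a stereocentre here and is formed racemic on purpose, and cold, weakly basic conditions protect the enolisable ketone.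

**Step 8**
Reactants: 14 rac-5,7-bis(benzyloxy)-2-[3,4,5-tris(benzyloxy)phenyl]chroman-3-one
Product: 15 (2R,3R)-5,7-bis(benzyloxy)-2-[3,4,5-tris(benzyloxy)phenyl]chroman-3-ol
Conditions: RuCl(p-cymene)[(R,R)-TsDPEN] (2 mol%), HCO2H/Et3N (5:2), EtOAc, 40 °C, argon
Reagents that add atoms: none
Why: Noyori–Ikariya asymmetric transfer hydrogenation under dynamic kinetic resolution, in which the acidic C2–H (benzylic, α-oxy, α-keto) lets the ketone enantiomers interconvert through the enol faster than they are reduced, and the catalyst should reduce the (2R)-ketone preferentially by hydride delivery to the Si face of C3, anti to the C2 aryl group, so the ligand sets C3 as R and the anti approach sets the cis (2R,3R) relationship.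

**Step 9**
Reactants: 16 methyl 3,4-dihydroxy-5-methoxybenzoate
Product: 17 methyl 3,4-bis(benzyloxy)-5-methoxybenzoate
Conditions: BnBr (2.4 equiv), K2CO3, DMF, 60 °C
Reagents that add atoms: benzyl bromide, BrCc1ccccc1
Why: Williamson ether synthesis on both phenols (SN2 at the benzylic carbon), which leaves the methyl ester and the methyl ether untouched.

**Step 10**
Reactants: 17 methyl 3,4-bis(benzyloxy)-5-methoxybenzoate
Product: 18 3,4-bis(benzyloxy)-5-methoxybenzoic acid
Conditions: LiOH·H2O, THF/MeOH/H2O, 50 °C; then 1 M HCl to pH 2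
Reagents that add atoms: lithium hydroxide, [Li+].[OH-]
Why: Ester saponification by acyl–oxygen cleavage, to which the aryl benzyl and methyl ethers are inert.

**Step 11**
Reactants: 15 (2R,3R)-5,7-bis(benzyloxy)-2-[3,4,5-tris(benzyloxy)phenyl]chroman-3-ol; 18 3,4-bis(benzyloxy)-5-methoxybenzoic acid
Product: 19 (2R,3R)-5,7-bis(benzyloxy)-2-[3,4,5-tris(benzyloxy)phenyl]chroman-3-yl 3,4-bis(benzyloxy)-5-methoxybenzoate
Conditions: DCC, DMAP (0.3 equiv), CH2Cl2, 0 °C to rt
Reagents that add atoms: none
Why: Steglich esterification, in which the O-acylisourea is converted by DMAP into an acylpyridinium ion that acylates the hindered axial C3 hydroxyl at oxygen, so no bond to C2 or C3 is broken and both stereocentres are kept.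

**Step 12**
Reactants: 19 (2R,3R)-5,7-bis(benzyloxy)-2-[3,4,5-tris(benzyloxy)phenyl]chroman-3-yl 3,4-bis(benzyloxy)-5-methoxybenzoate
Product: 20 (−)-epigallocatechin 3-(3-methyl-gallate)
Conditions: H2 (1 atm), Pd(OH)2/C (20 wt%), THF/MeOH (1:1), rt; filtration and evaporation under argon without heating
Reagents that add atoms: none
Why: Catalytic hydrogenolysis of the seven O-benzyl ethers under neutral conditions at room temperature, which should leave the ester, the methyl ether and the base- and heat-sensitive C2 configuration unchanged.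

**Compound list**
1 | 3,5-bis(benzyloxy)phenol | Oc1cc(OCc2ccccc2)cc(OCc2ccccc2)c1 | starting material
2 | 3,5-bis(benzyloxy)-2-iodophenol | Oc1cc(OCc2ccccc2)cc(OCc2ccccc2)c1I | intermediate
3 | 3,4,5-tris(benzyloxy)benzaldehyde | O=Cc1cc(OCc2ccccc2)c(OCc2ccccc2)c(OCc2ccccc2)c1 | starting material
4 | 1,2,3-tris(benzyloxy)-5-ethynylbenzene | C#Cc1cc(OCc2ccccc2)c(OCc2ccccc2)c(OCc2ccccc2)c1 | intermediate
5 | 3,5-bis(benzyloxy)-2-{[3,4,5-tris(benzyloxy)phenyl]ethynyl}phenol | Oc1cc(OCc2ccccc2)cc(OCc2ccccc2)c1C#Cc1cc(OCc2ccccc2)c(OCc2ccccc2)c(OCc2ccccc2)c1 | intermediate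
6 | 4,6-bis(benzyloxy)-2-[3,4,5-tris(benzyloxy)phenyl]benzofuran | c1c(-c2cc(OCc3ccccc3)c(OCc3ccccc3)c(OCc3ccccc3)c2)oc2cc(OCc3ccccc3)cc(OCc3ccccc3)c12 | intermediate
7 | bromoform | BrC(Br)Br | starting material
8 | rac-4,6-bis(benzyloxy)-1,1-dibromo-1a-[3,4,5-tris(benzyloxy)phenyl]-1a,6b-dihydro-1H-cyclopropa[b]benzofuran (cis-fused gem-dibromocyclopropane across the furan C2–C3 bond of 6) | BrC1(Br)C2c3c(OCc4ccccc4)cc(OCc4ccccc4)cc3OC12c1cc(OCc2ccccc2)c(OCc2ccccc2)c(OCc2ccccc2)c1 | intermediate
9 | rac-5,7-bis(benzyloxy)-3-bromo-2-tert-butoxy-2-[3,4,5-tris(benzyloxy)phenyl]-2H-chromene | CC(C)(C)OC1(c2cc(OCc3ccccc3)c(OCc3ccccc3)c(OCc3ccccc3)c2)Oc2cc(OCc3ccccc3)cc(OCc3ccccc3)c2C=C1Br | intermediate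
10 | 5,7-bis(benzyloxy)-3-bromo-2-[3,4,5-tris(benzyloxy)phenyl]chromenylium bromide | Brc1cc2c(OCc3ccccc3)cc(OCc3ccccc3)cc2[o+]c1-c1cc(OCc2ccccc2)c(OCc2ccccc2)c(OCc2ccccc2)c1.[Br-] | intermediate
11 | 5,7-bis(benzyloxy)-3-bromo-2-[3,4,5-tris(benzyloxy)phenyl]-4H-chromene | BrC1=C(c2cc(OCc3ccccc3)c(OCc3ccccc3)c(OCc3ccccc3)c2)Oc2cc(OCc3ccccc3)cc(OCc3ccccc3)c2C1 | intermediate
12 | 2-{5,7-bis(benzyloxy)-2-[3,4,5-tris(benzyloxy)phenyl]-4H-chromen-3-yl}-4,4,5,5-tetramethyl-1,3,2-dioxaborolane | CC1(C)OB(OC1(C)C)C1=C(c2cc(OCc3ccccc3)c(OCc3ccccc3)c(OCc3ccccc3)c2)Oc2cc(OCc3ccccc3)cc(OCc3ccccc3)c2C1 | intermediate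
13 | 5,7-bis(benzyloxy)-2-[3,4,5-tris(benzyloxy)phenyl]-4H-chromen-3-ol | OC1=C(c2cc(OCc3ccccc3)c(OCc3ccccc3)c(OCc3ccccc3)c2)Oc2cc(OCc3ccccc3)cc(OCc3ccccc3)c2C1 | intermediate
14 | rac-5,7-bis(benzyloxy)-2-[3,4,5-tris(benzyloxy)phenyl]chroman-3-one (C2 racemic) | O=C1Cc2c(OCc3ccccc3)cc(OCc3ccccc3)cc2OC1c1cc(OCc2ccccc2)c(OCc2ccccc2)c(OCc2ccccc2)c1 | intermediate
15 | (2R,3R)-5,7-bis(benzyloxy)-2-[3,4,5-tris(benzyloxy)phenyl]chroman-3-ol | O[C@@H]1Cc2c(OCc3ccccc3)cc(OCc3ccccc3)cc2O[C@@H]1c1cc(OCc2ccccc2)c(OCc2ccccc2)c(OCc2ccccc2)c1 | intermediate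
16 | methyl 3,4-dihydroxy-5-methoxybenzoate | COC(=O)c1cc(O)c(O)c(OC)c1 | starting material
17 | methyl 3,4-bis(benzyloxy)-5-methoxybenzoate | COC(=O)c1cc(OCc2ccccc2)c(OCc2ccccc2)c(OC)c1 | intermediate
18 | 3,4-bis(benzyloxy)-5-methoxybenzoic acid | OC(=O)c1cc(OCc2ccccc2)c(OCc2ccccc2)c(OC)c1 | intermediate
19 | (2R,3R)-5,7-bis(benzyloxy)-2-[3,4,5-tris(benzyloxy)phenyl]chroman-3-yl 3,4-bis(benzyloxy)-5-methoxybenzoate | COc1cc(C(=O)O[C@@H]2Cc3c(OCc4ccccc4)cc(OCc4ccccc4)cc3O[C@@H]2c2cc(OCc3ccccc3)c(OCc3ccccc3)c(OCc3ccccc3)c2)cc(OCc2ccccc2)c1OCc1ccccc1 | intermediate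
20 | (−)-epigallocatechin 3-(3-methyl-gallate) | COc1cc(C(=O)O[C@@H]2Cc3c(O)cc(O)cc3O[C@@H]2c2cc(O)c(O)c(O)c2)cc(O)c1O | target

**Step count**
Total: 12 steps. Longest linear sequence: 9 steps (steps 1, 3, 4, 5, 6, 7, 8, 11, 12).

**Steps most likely to fail**

Step 4. The carbene may be used up by tert-butoxide and tert-butanol, or may attack benzylic C–H bonds, faster than it adds to the weakly aromatic furan bond. The cation may also degrade under base before it is re-ionised, and prolonged contact with HBr could cleave benzyl ethers. The fallback builds ring C by cyclisation instead of ring expansion; it sets out from aldehyde 3 and comes back at ketone 14. Claisen–Schmidt condensation of 3 with purchased 1-[2-hydroxy-4,6-bis(benzyloxy)phenyl]ethanone F1 (KOH, EtOH/THF, rt) should give (E)-1-[2-hydroxy-4,6-bis(benzyloxy)phenyl]-3-[3,4,5-tris(benzyloxy)phenyl]prop-2-en-1-one F2. Reduction with NaBH4 (THF/EtOH, then AcOH) and cyclisation of the resulting allylic alcohol should give rac-5,7-bis(benzyloxy)-2-[3,4,5-tris(benzyloxy)phenyl]-2H-chromene F3. Hydroboration–oxidation (BH3·THF, then H2O2/NaOH) places oxygen at C3, anti to the aryl group, and should give rac-2,3-trans-5,7-bis(benzyloxy)-2-[3,4,5-tris(benzyloxy)phenyl]chroman-3-ol F4. Dess–Martin oxidation of F4 gives ketone 14, and the route continues with step 8.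

Step 8. Both flanks of the carbonyl group are benzylic, so enantioface discrimination may be poor, and C2 epimerisation may be too slow relative to reduction; either would lower the enantiomeric purity or the cis selectivity. The fallback replaces catalyst control by substrate control and resolution; it sets out from ketone 14 and comes back at alcohol 15. Reduction with LiBH(s-Bu)3 (THF, −78 °C) delivers hydride anti to the C2 aryl group and should give rac-cis-5,7-bis(benzyloxy)-2-[3,4,5-tris(benzyloxy)phenyl]chroman-3-ol F5. Preparative chromatography on a chiral stationary phase then separates the (2R,3R)-enantiomer, which is 15.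

Step 6. The electron-rich 4H-chromene may lose its bromine by protodehalogenation or be re-aromatised to a flavylium ion under palladium catalysis and heat, and the alkenyl boronate may not survive purification. The fallback replaces borylation and oxidation by C–N coupling and hydrolysis; it sets out from bromide 11 and comes back at ketone 14. Buchwald–Hartwig amination of 11 with morpholine (Pd2(dba)3, BINAP, NaOt-Bu, toluene, 80 °C) should give the enamine 4-{5,7-bis(benzyloxy)-2-[3,4,5-tris(benzyloxy)phenyl]-4H-chromen-3-yl}morpholine F6. Mild hydrolysis (aqueous AcOH, THF, rt) gives ketone 14, so steps 6 and 7 are both bypassed.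

**Further compounds**
F1 | step 4 | 1-[2-hydroxy-4,6-bis(benzyloxy)phenyl]ethanone | CC(=O)c1c(O)cc(OCc2ccccc2)cc1OCc1ccccc1
F2 | step 4 | (E)-1-[2-hydroxy-4,6-bis(benzyloxy)phenyl]-3-[3,4,5-tris(benzyloxy)phenyl]prop-2-en-1-one | O=C(/C=C/c1cc(OCc2ccccc2)c(OCc2ccccc2)c(OCc2ccccc2)c1)c1c(O)cc(OCc2ccccc2)cc1OCc1ccccc1
F3 | step 4 | rac-5,7-bis(benzyloxy)-2-[3,4,5-tris(benzyloxy)phenyl]-2H-chromene | C1(c2cc(OCc3ccccc3)c(OCc3ccccc3)c(OCc3ccccc3)c2)Oc2cc(OCc3ccccc3)cc(OCc3ccccc3)c2C=C1
F4 | step 4 | rac-2,3-trans-5,7-bis(benzyloxy)-2-[3,4,5-tris(benzyloxy)phenyl]chroman-3-ol (both enantiomers) | O[C@H]1Cc2c(OCc3ccccc3)cc(OCc3ccccc3)cc2O[C@@H]1c1cc(OCc2ccccc2)c(OCc2ccccc2)c(OCc2ccccc2)c1.O[C@@H]1Cc2c(OCc3ccccc3)cc(OCc3ccccc3)cc2O[C@H]1c1cc(OCc2ccccc2)c(OCc2ccccc2)c(OCc2ccccc2)c1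
F5 | step 8 | rac-cis-5,7-bis(benzyloxy)-2-[3,4,5-tris(benzyloxy)phenyl]chroman-3-ol (both enantiomers) | O[C@@H]1Cc2c(OCc3ccccc3)cc(OCc3ccccc3)cc2O[C@@H]1c1cc(OCc2ccccc2)c(OCc2ccccc2)c(OCc2ccccc2)c1.O[C@H]1Cc2c(OCc3ccccc3)cc(OCc3ccccc3)cc2O[C@H]1c1cc(OCc2ccccc2)c(OCc2ccccc2)c(OCc2ccccc2)c1
F6 | step 6 | 4-{5,7-bis(benzyloxy)-2-[3,4,5-tris(benzyloxy)phenyl]-4H-chromen-3-yl}morpholine | C1COCCN1C1=C(c2cc(OCc3ccccc3)c(OCc3ccccc3)c(OCc3ccccc3)c2)Oc2cc(OCc3ccccc3)cc(OCc3ccccc3)c2C1
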